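The C6–C7 bond is the disconnection on which everything rests (numbering: lactone carbonyl C1, alkylidene carbon C2, ring carbons C3 and C4, exocyclic CH C5, CH2 C6, acetoxy carbon C7). The route exploits that C6 is the γ-carbon of the α-alkylidene γ-butyrolactone ring, vinylogous to C1 through C2=C5, while C7 is an allylic carbinol beside the C8=C9 alkene, i.e. the carbonyl carbon of an α-methyl enal. A catalytic asymmetric vinylogous Mukaiyama aldol therefore forms C6–C7, the 7S carbinol and the conjugated (E)-C2=C5 alkene in one operation. Its precursors are the deoxyribose-derived cyclic silyl dienolate (2-silyloxy-3-vinyl-4,5-dihydrofuran, O3 silylated) and the neryl-ester enal.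

Key step: step 11

Remarks on the chemistry
- TBS = tert-butyldimethylsilyl. Ring compounds are described with the C1–C7 numbering above; C8=C9 is the trisubstituted alkene next to C7.
- The catalyst of step 11 is the (S,S)-bisphosphoramide C51H52N6O2P2: two cyclic phosphoramide units, each built from (S)-N,N'-dimethyl-1,1'-binaphthyl-2,2'-diamine and a P=O group, joined at phosphorus through the two nitrogen atoms of N,N'-dimethylpentane-1,5-diamine.
- Assumption: the (R,R)-enantiomer of this catalyst is taken to steer the nucleophile to the Re face of conjugated aldehydes, so the (S,S)-enantiomer is specified for Si-face attack and 7S. The configuration of 20 should be checked by Mosher ester analysis and the antipodal catalyst used if the sense proves opposite.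
- Compound 11 is carried as an E/Z mixture (drawn as E), because both isomers give the same dienolate.

Step 1
Reactants: 1 2-deoxy-D-ribose
Product: 2 2-deoxy-D-ribono-1,4-lactone
Conditions: Br2, H2O, rt; NaHCO3 to pH 6; concentration
Reagents that add atoms: none
Why: Bromine-water oxidation of the aldose hemiacetal to the aldonolactone should give the five-membered lactone on concentration, with the two sugar stereocentres (later C3 and C4) untouched.

Step 2
Reactants: 2 2-deoxy-D-ribono-1,4-lactone
Product: 3 3,5-di-O-TBS-2-deoxy-D-ribono-1,4-lactone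
Conditions: TBSCl (2.5 equiv), imidazole, DMF, rt
Reagents that add atoms: tert-butyldimethylsilyl chloride, CC(C)(C)[Si](C)(C)Cl
Why: Silyl ether formation with a silyl chloride and imidazole should cap both hydroxyls and leave the lactone intact.

Step 3
Reactants: 3 3,5-di-O-TBS-2-deoxy-D-ribono-1,4-lactone
Product: 4 3-O-TBS-2-deoxy-D-ribono-1,4-lactone (primary hydroxyl free)
Conditions: CF3CO2H/H2O/THF (1:1:4), 0 °C
Reagents that add atoms: none
Why: Acid-catalysed silyl ether hydrolysis is much faster at an unhindered primary oxygen than at a secondary one, so this selective primary desilylation should free only the CH2OH group while the lactone survives the cold aqueous acid.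

Step 4
Reactants: 4 3-O-TBS-2-deoxy-D-ribono-1,4-lactone
Product: 5 (2S,3S)-3-(TBS-oxy)-5-oxotetrahydrofuran-2-carbaldehyde
Conditions: Dess–Martin periodinane, CH2Cl2, 0 °C to rt; used crude
Reagents that add atoms: none
Why: Dess–Martin oxidation of the primary alcohol runs under near-neutral conditions, which should spare the C4 stereocentre next to the new aldehyde and avoid β-elimination of the C3 silyloxy group.

Step 5
Reactants: 5 (2S,3S)-3-(TBS-oxy)-5-oxotetrahydrofuran-2-carbaldehyde
Product: 6 (4S,5R)-4-(TBS-oxy)-5-(2-methylprop-1-en-1-yl)dihydrofuran-2(3H)-one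
Conditions: [i-PrPPh3]I, n-BuLi, THF, 0 °C; ylide added slowly to 5, THF, −78 °C to 0 °C
Reagents that add atoms: isopropyltriphenylphosphonium iodide, CC(C)[P+](c1ccccc1)(c1ccccc1)c1ccccc1.[I-]
Why: Wittig olefination with a non-stabilised ylide is far faster at an aldehyde than at a lactone carbonyl, and adding the ylide to cold 5 keeps base from building up, so C4 should keep its configuration, while the new alkene carries two methyl groups and has no geometry to control.

Step 6
Reactants: 6 (4S,5R)-4-(TBS-oxy)-5-(2-methylprop-1-en-1-yl)dihydrofuran-2(3H)-one; 7 acetaldehyde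
Product: 9 aldol adduct (1-hydroxyethyl group at C2 trans to the C3 silyloxy group; carbinol epimers), via lithium enolate 8 (not isolated)
Conditions: LiN(i-Pr)2, THF, −78 °C; MeCHO, −78 °C; satd aq NH4Cl
Reagents that add atoms: none
Why: Aldol addition of the lactone lithium enolate to acetaldehyde should occur anti to the C3 silyloxy group, β-silyloxy lactone enolates being stable to elimination at −78 °C, and the two new stereocentres are erased in step 7, so their ratio does not matter.

Step 7
Reactants: 9 aldol adduct
Product: 11 (4S,5R)-3-ethylidene-4-(TBS-oxy)-5-(2-methylprop-1-en-1-yl)dihydrofuran-2(3H)-one (E/Z mixture), via mesylate 10 (not isolated)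
Conditions: MsCl, Et3N, CH2Cl2, 0 °C; then DBU, 0 °C to rt
Reagents that add atoms: none
Why: Mesylation followed by base-induced E1cB elimination should give the conjugated ethylidene lactone, because methanesulfonate leaves far more readily than the ring silyloxy group.

Step 8
Reactants: 11 ethylidene lactone (E/Z mixture)
Product: 13 fragment 1, the silyl dienolate (4S,5R)-2,4-bis(TBS-oxy)-5-(2-methylprop-1-en-1-yl)-3-vinyl-4,5-dihydrofuran, via lithium dienolate 12 (not isolated)
Conditions: LiN(i-Pr)2, DMPU, THF, −78 °C, 20 min; TBSCl, −78 to 0 °C; pentane, filtration under Ar; used crude and cold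
Reagents that add atoms: tert-butyldimethylsilyl chloride, CC(C)(C)[Si](C)(C)Cl
Why: γ-Deprotonation of the α,β-unsaturated lactone at the C6 methyl group, its only vinylogously acidified position, and O-silylation of the extended enolate (silyl dienol ether formation) should give the cyclic silyl ketene acetal, the cold and short-lived enolate being expected neither to expel the C3 silyloxy group nor to undergo the thermal Claisen ring contraction open to an O-allyl ketene acetal.

Step 9
Reactants: 14 nerol; 15 (E)-3-methylpent-2-enoic acid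
Product: 16 neryl (E)-3-methylpent-2-enoate
Conditions: DCC, 4-(dimethylamino)pyridine (cat.), CH2Cl2, 0 °C to rt
Reagents that add atoms: none
Why: Steglich esterification of a primary allylic alcohol is mild enough that the Z geometry of nerol and the E geometry of the enoate should both be preserved.

Step 10
Reactants: 16 neryl (E)-3-methylpent-2-enoate
Product: 18 fragment 2, (2Z,6E)-3,7-dimethyl-8-oxoocta-2,6-dien-1-yl (E)-3-methylpent-2-enoate, via allylic alcohol 17 (not isolated)
Conditions: SeO2 (cat.), t-BuOOH, salicylic acid (cat.), CH2Cl2, rt; crude mixture, then MnO2, CH2Cl2, rt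
Reagents that add atoms: selenium dioxide, O=[Se]=O (oxygen donor, turned over by tert-butyl hydroperoxide, CC(C)(C)OO)
Why: SeO2 allylic oxidation (ene reaction then [2,3]-sigmatropic shift) attacks the electron-rich terminal trisubstituted alkene at its (E)-methyl group, the other two alkenes being deactivated by the ester groups, and MnO2 oxidation of the allylic alcohol then converges alcohol and any aldehyde already formed on the (E)-enal.

Step 11
Reactants: 13 fragment 1 (silyl dienolate); 18 fragment 2 (enal)
Product: 20 7-hydroxy-3-O-TBS precursor of the target (7S; E at C2=C5), via trichlorosilyl ether 19 (not isolated)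
Conditions: SiCl4 (1.1 equiv), (S,S)-bisphosphoramide C51H52N6O2P2 (5 mol %), i-Pr2NEt (10 mol %), CH2Cl2, −78 °C; satd aq NaHCO3
Reagents that add atoms: none
Why: The phosphoramide-ligated trichlorosilyl cation formed from SiCl4 binds the aldehyde oxygen of 18, the terminal CH2 (C6) of 13 adds to C7 through an open transition state, and chloride then removes the silyl group from the resulting oxocarbenium ion, leaving the lactone, the C2=C5 alkene and the trichlorosilyl ether 19, which is hydrolysed to 20 on work-up. The closest known reaction type is the Lewis-base-activated SiCl4 vinylogous Mukaiyama aldol of ester-derived silyl dienolates with conjugated aldehydes. No ring is closed, so no mode of closure arises; one C–C bond and one stereocentre are formed. C7 is set by the catalyst alone, the ring stereocentres being five bonds away: the (S,S)-catalyst is chosen to expose the Si face of the enal, which corresponds to 7S because C8 outranks C6. The step needs γ- over α-attack (secured by the fully substituted C2 and the bulky ion pair), 1,2- over 1,4-addition (secured by the α-methyl group of the enal and activation at the carbonyl oxygen), and E geometry at C2=C5 (secured by reaction through the s-trans diene conformer, in which C6 avoids the in-plane silyloxy group on C1 and so ends trans to the carbonyl).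

Step 12
Reactants: 20 7-hydroxy-3-O-TBS precursor
Product: 21 7-O-acetyl-3-O-TBS compound
Conditions: Ac2O, pyridine, 4-(dimethylamino)pyridine (cat.), CH2Cl2, 0 °C
Reagents that add atoms: acetic anhydride, CC(=O)OC(C)=O
Why: Nucleophile-catalysed acylation of the secondary allylic alcohol with acetic anhydride proceeds with retention at C7, and the mild base should not trigger vinylogous elimination of the new acetate.

Step 13
Reactants: 21 7-O-acetyl-3-O-TBS compound
Product: 22 target CNP0168501.1
Conditions: HF·pyridine, pyridine, THF, 0 °C to rt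
Reagents that add atoms: none
Why: Fluoride-mediated silyl ether cleavage with pyridine-buffered HF·pyridine is not basic enough to cause acetate loss or elimination and not acidic enough to ionise the allylic C7 and C4 oxygens, so the C3 hydroxyl should be freed without touching any stereocentre.

Compound list
1 | 2-deoxy-D-ribose | O=CC[C@H](O)[C@H](O)CO | starting material
2 | 2-deoxy-D-ribono-1,4-lactone, (4S,5R)-4-hydroxy-5-(hydroxymethyl)dihydrofuran-2(3H)-one | O=C1C[C@H](O)[C@@H](CO)O1 | intermediate
3 | 3,5-di-O-TBS-2-deoxy-D-ribono-1,4-lactone | O=C1C[C@H](O[Si](C)(C)C(C)(C)C)[C@@H](CO[Si](C)(C)C(C)(C)C)O1 | intermediate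
4 | 3-O-TBS-2-deoxy-D-ribono-1,4-lactone, (4S,5R)-4-(TBS-oxy)-5-(hydroxymethyl)dihydrofuran-2(3H)-one | O=C1C[C@H](O[Si](C)(C)C(C)(C)C)[C@@H](CO)O1 | intermediate
5 | (2S,3S)-3-(TBS-oxy)-5-oxotetrahydrofuran-2-carbaldehyde | O=C1C[C@H](O[Si](C)(C)C(C)(C)C)[C@@H](C=O)O1 | intermediate
6 | (4S,5R)-4-(TBS-oxy)-5-(2-methylprop-1-en-1-yl)dihydrofuran-2(3H)-one | O=C1C[C@H](O[Si](C)(C)C(C)(C)C)[C@@H](C=C(C)C)O1 | intermediate
7 | acetaldehyde | CC=O | starting material
8 | lithium enolate of 6 | [Li]OC1=C[C@H](O[Si](C)(C)C(C)(C)C)[C@@H](C=C(C)C)O1 | intermediate (not isolated)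
9 | aldol adduct, (3S,4S,5R)-4-(TBS-oxy)-3-(1-hydroxyethyl)-5-(2-methylprop-1-en-1-yl)dihydrofuran-2(3H)-one, carbinol epimers | O=C1[C@@H](C(C)O)[C@H](O[Si](C)(C)C(C)(C)C)[C@@H](C=C(C)C)O1 | intermediate
10 | methanesulfonate of 9 | O=C1[C@@H](C(C)OS(C)(=O)=O)[C@H](O[Si](C)(C)C(C)(C)C)[C@@H](C=C(C)C)O1 | intermediate (not isolated)
11 | (4S,5R)-3-ethylidene-4-(TBS-oxy)-5-(2-methylprop-1-en-1-yl)dihydrofuran-2(3H)-one, E/Z mixture, E isomer drawn | C/C=C1/C(=O)O[C@H](C=C(C)C)[C@H]1O[Si](C)(C)C(C)(C)C | intermediate
12 | lithium dienolate of 11 | C=CC1=C(O[Li])O[C@H](C=C(C)C)[C@H]1O[Si](C)(C)C(C)(C)C | intermediate (not isolated)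
13 | fragment 1, (4S,5R)-2,4-bis(TBS-oxy)-5-(2-methylprop-1-en-1-yl)-3-vinyl-4,5-dihydrofuran | C=CC1=C(O[Si](C)(C)C(C)(C)C)O[C@H](C=C(C)C)[C@H]1O[Si](C)(C)C(C)(C)C | intermediate
14 | nerol, (Z)-3,7-dimethylocta-2,6-dien-1-ol | OC/C=C(/C)CCC=C(C)C | starting material
15 | (E)-3-methylpent-2-enoic acid | CC/C(C)=C/C(=O)O | starting material
16 | neryl (E)-3-methylpent-2-enoate | CC/C(C)=C/C(=O)OC/C=C(/C)CCC=C(C)C | intermediate
17 | (2Z,6E)-8-hydroxy-3,7-dimethylocta-2,6-dien-1-yl (E)-3-methylpent-2-enoate | CC/C(C)=C/C(=O)OC/C=C(/C)CC/C=C(\C)CO | intermediate (not isolated)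
18 | fragment 2, (2Z,6E)-3,7-dimethyl-8-oxoocta-2,6-dien-1-yl (E)-3-methylpent-2-enoate | CC/C(C)=C/C(=O)OC/C=C(/C)CC/C=C(\C)C=O | intermediate
19 | 7-O-trichlorosilyl ether of 20 | CC/C(C)=C/C(=O)OC/C=C(/C)CC/C=C(\C)[C@H](C/C=C1/C(=O)O[C@H](C=C(C)C)[C@H]1O[Si](C)(C)C(C)(C)C)O[Si](Cl)(Cl)Cl | intermediate (not isolated)
20 | (2Z,6E,8S,10E)-10-[(4S,5R)-4-(TBS-oxy)-5-(2-methylprop-1-en-1-yl)-2-oxodihydrofuran-3(2H)-ylidene]-8-hydroxy-3,7-dimethyldeca-2,6-dien-1-yl (E)-3-methylpent-2-enoate (7S in the C1–C7 numbering) | CC/C(C)=C/C(=O)OC/C=C(/C)CC/C=C(\C)[C@H](C/C=C1/C(=O)O[C@H](C=C(C)C)[C@H]1O[Si](C)(C)C(C)(C)C)O | intermediate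
21 | 7-O-acetate of 20 | CC/C(C)=C/C(=O)OC/C=C(/C)CC/C=C(\C)[C@H](C/C=C1/C(=O)O[C@H](C=C(C)C)[C@H]1O[Si](C)(C)C(C)(C)C)OC(C)=O | intermediate
22 | CNP0168501.1, (2Z,6E,8S,10E)-8-acetoxy-10-[(4S,5R)-4-hydroxy-5-(2-methylprop-1-en-1-yl)-2-oxodihydrofuran-3(2H)-ylidene]-3,7-dimethyldeca-2,6-dien-1-yl (E)-3-methylpent-2-enoate | CC/C(C)=C/C(=O)OC/C=C(/C)CC/C=C(\C)[C@H](C/C=C1/C(=O)O[C@H](C=C(C)C)[C@H]1O)OC(C)=O | target

Total step count: 13. Longest linear sequence: 11 steps (steps 1–8 and 11–13, from 2-deoxy-D-ribose); fragment 2 takes 2 steps (9 and 10).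

Steps most likely to fail

1. Step 11. What may go wrong: insufficient facial discrimination at C7 by the catalyst for this α-methyl enal, competing α-attack or Z-alkene formation, or protodesilylation of the dienolate by adventitious HCl before it adds. The fallback sets out from 13 and 18 and comes back at 20. The same C6–C7 bond is made without asking for stereocontrol, by a BF3·OEt2-promoted vinylogous Mukaiyama aldol in CH2Cl2 at −78 °C, which should give the C7-epimeric alcohol mixture F1. Dess–Martin oxidation then gives the C7 ketone F2. Corey–Bakshi–Shibata reduction with (R)-1-methyl-3,3-diphenyltetrahydro-1H,3H-pyrrolo[1,2-c][1,3,2]oxazaborole (C18H20BNO) and catecholborane in toluene at −78 °C, in which the α-methylalkenyl arm acts as the large group, should return the 7S alcohol 20.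

2. Step 8. What may go wrong: loss of the C3 silyloxy group by E1cB elimination from the lithium dienolate, or hydrolysis of the ketene acetal during handling. The fallback sets out from 11 and comes back at 13. The silyl ether is first removed with HF·pyridine to give the hydroxy ethylidene lactone F3. Two equivalents of LiN(i-Pr)2 in THF/DMPU at −78 °C then generate the dilithio alkoxide–dienolate F4, whose alkoxide cannot act as a leaving group (the principle behind Frater–Seebach alkylations). Double silylation with excess TBSCl installs both silyl groups of 13 in one operation.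

3. Step 5. What may go wrong: epimerisation at C4 or β-elimination of the C3 silyloxy group in the aldehyde under the basic ylide, or attack of the ylide on the lactone carbonyl. The fallback sets out from 5 and comes back at 6. Non-basic Lombardo–Takai methylenation with Zn, CH2Br2 and TiCl4 in THF/CH2Cl2, which tolerates enolisable aldehydes and lactones, should give the vinyl lactone F5. Olefin cross-metathesis with excess 2-methyl-2-butene and the second-generation Grubbs catalyst RuCl2(=CHPh)(PCy3)(1,3-dimesitylimidazolidin-2-ylidene) then converts the vinyl group into the 2-methylprop-1-enyl group of 6.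

Further compounds
F1 | step 11 | C7-epimeric alcohol mixture (7RS form of 20) | CC/C(C)=C/C(=O)OC/C=C(/C)CC/C=C(\C)C(O)C/C=C1/C(=O)O[C@H](C=C(C)C)[C@H]1O[Si](C)(C)C(C)(C)C
F2 | step 11 | C7 ketone | CC/C(C)=C/C(=O)OC/C=C(/C)CC/C=C(\C)C(=O)C/C=C1/C(=O)O[C@H](C=C(C)C)[C@H]1O[Si](C)(C)C(C)(C)C
F3 | step 8 | hydroxy ethylidene lactone, (4S,5R)-3-ethylidene-4-hydroxy-5-(2-methylprop-1-en-1-yl)dihydrofuran-2(3H)-one, E isomer drawn | C/C=C1/C(=O)O[C@H](C=C(C)C)[C@H]1O
F4 | step 8 | dilithio alkoxide–dienolate | C=CC1=C(O[Li])O[C@H](C=C(C)C)[C@H]1O[Li]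
F5 | step 5 | vinyl lactone, (4S,5R)-4-(TBS-oxy)-5-vinyldihydrofuran-2(3H)-one | O=C1C[C@H](O[Si](C)(C)C(C)(C)C)[C@@H](C=C)O1
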